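The readings were computed for substances that don't exist; noise was put on by code.

The last reading of the south-west flask, at 144 h, shows target 54% and starting material 17%, and you take this flask over at 8.0 d.

in all of them: starting material 0.029 M; second substrate 0.0145 M; free catalyst 17 µM; temperature 0 °C

|  | coupling partner | protic impurity | remark | time |
|---|---|---|---|---|
| south-west | 0.029 M | 8.7 mM | the very flask that is asked about, followed so far |  |
| flask | 0.0290 M | 8.70 mM |  | 8.0 d |

south-west run (percent of the starting material charged)

| time / h | target / % | starting material / % |
|---|---|---|
| 30.0 | 31 | 40 |
| 60.0 | 40 | 26 |
| 96.0 | 50 | 21 |
| 120 | 53 | 16 |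
| 144 | 54 | 17 |

(each reading ± 2 percentage points)

- target taken out counts as made
- additions bring no volume worth counting
- the earlier runs do not show what temperature does; that part of a forecast is a guess

- dusk: at 8.0 d add coupling partner, 50.0% of the amount charged, then wait 8.0 d
- dawn: at 8.0 d raise the temperature by 10 K, then wait 8.0 d
- midnight: at 8.0 d add free catalyst, 100% of the amount charged, then wait 8.0 d
- spring: change nothing and wait 8.0 d more
- winter: at 8.0 d take out 90% of the target then present, then wait 8.0 d

* target, in percent of the starting material first charged, at 8.0 d
* what to do for the largest gain in target; "none" if nothing gains more than 2 percentage points (dusk / dawn / midnight / spring / winter / none)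
* target present, with what was taken out counted in, in percent of the starting material first charged, after dawn
* target present, with what was taken out counted in, in percent of the starting material first charged, after midnight

Follow one molecule of starting material through the south-west flask. At its first fork it meets protic impurity, whose charge equals 30.0% of the starting material. Target plus starting material reads 71.0% at 30.0 h and 71.0% at 144 h, so I count that share as lost and 70.0% as the ceiling for target. At its second fork it needs a coupling partner. The readings do not show second substrate, but I assume that it spends one coupling partner per molecule too. So I reckon:

partner demand = (c starting material − c protic impurity + c second substrate) / c coupling partner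

partner demand = (0.029 M − 8.70 mM + 0.0145 M) / 0.0290 M = 1.20

This partner demand is the usable substrate per coupling partner charged, and it stands above one, so by my reckoning coupling partner falls short.

Dusk adds 0.0145 M of coupling partner and brings the demand to 0.800, below one. Add that, then. Leave the catalyst and the bath alone, since neither brings coupling partner and the demand stays at 1.20.

The forecast gives 56% at 8.0 d, 62% after dawn and 65% after midnight, and it chooses midnight, noting “Extra partner wins only if partner is limiting”. I part from it on the choice: I take dusk, with room of up to 14 percentage points below the ceiling.

The flask gives 56.7% at 8.0 d, 59.1% after dawn and 59.2% after midnight, and dusk gains 13 points, against 2.5 points for midnight.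

    starting material + free catalyst ⇌ catalyst intermediate A (K = 18.0 /M, k = 1.70 /M/s, Ea = 55.0 kJ/mol, ΔH = −17.0 kJ/mol)
    coupling partner + catalyst intermediate A → free catalyst + target (k = 2.00 /M/s, Ea = 53.0 kJ/mol)
    second substrate + free catalyst ⇌ catalyst intermediate B (K = 69.0 /M, k = 1.10 /M/s, Ea = 55.0 kJ/mol, ΔH = −12.0 kJ/mol)
    coupling partner + catalyst intermediate B → free catalyst + second product (k = 0.510 /M/s, Ea = 56.0 kJ/mol)
    starting material + protic impurity → quenched substrate (k = 0.0440 /M/s, Ea = 62.0 kJ/mol)
    (constants at 0 °C)

In this flask, with its demand of 1.20, coupling partner is the limiting reagent of the coupling: 4.67% of its charge is left at 192 h, beside starting material at 13.3%. The neighbouring flask, the same recipe with 0.073 M of coupling partner, has a demand of 0.477, which reckons 52.3% of that partner as spare. That neighbouring flask stands at 70.0% target with 52% of its coupling partner left.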